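The runs are calculated from invented constants, and the scatter is random.

The leftover came first: in the beta run, 31.0% of Q stood at 10.0 h against 45.5% of G, and the loss of Q, 19 percentage points, matched the D found, 18.9%.

| flask | Q | G | X | J | remark | time |
|---|---|---|---|---|---|---|
| gamma | 28 mM | 28 mM | 22.4 mM | 0.47 mM | run made earlier |  |
| delta | 28 mM | 28 mM | 22.4 mM | 0.81 mM | run made earlier |  |
| beta | 28 mM | 28 mM | 22.4 mM | 1.1 mM | run made earlier |  |
| maple | 28 mM | 28 mM | 22.4 mM | 1.4 mM |  | 10 h |
| alder | 28 mM | 28 mM | 22.4 mM | 0.50 mM |  | 10 h |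

- gamma (time / h: G / %, Q / %, D / %): 1.33: 50.7, 46.6, 2.3; 4.00: 50.5, 42.0, 6.1; 6.00: 49.1, 38.6, 10.4; 10.0: 48.6, 36.4, 13.1
- delta (time / h: G / %, Q / %, D / %): 2.50: 50.8, 42.4, 6.5; 5.00: 49.2, 38.0, 9.9; 8.00: 47.7, 34.6, 14.4; 10.0: 46.4, 33.6, 18.4
- beta (time / h: G / %, Q / %, D / %): 0.833: 48.6, 47.1, 4.6; 2.00: 49.8, 43.8, 8.1; 4.00: 49.3, 39.4, 13.8; 10.0: 45.5, 31.0, 18.9

(readings scatter by 1 percentage point)

- J is single-handed; Q and G are mirror images of each other, charged as a racemate, each of them at the stated concentration
- an excess is below zero if the other one leads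

- the flask that ends with the higher excess of G over Q among what is left of the two, or "neither" when 2 percentage points or less lies between them (maple / alder / neither)
- excess of G over Q among what is left of the two at the end, maple
- excess of G over Q among what is left of the two at the end, alder

I kept a ledger of X, the limiting reagent, taking one X per turn of the catalyst J, and counted turnovers, meaning D made per J charged. At 10.0 h the gamma, delta and beta runs gave 15.6, 12.7 and 9.62, so turnovers fell as J rose. Multiplying each D by the square root of beta's J over the run's own J gave 20.0%, 21.4% and 18.9%. Their mean, W = 20.1%, is my root-scaled yield.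

For maple, W gave D = 22.7%, or 9.08 turnovers. Of 22.4 mM of X, D took 12.7 mM, the G loss read from beta took 2.52 mM, and 7.18 mM stayed over. For alder, D = 13.6%, or 15.2 turnovers. D took 7.60 mM, the G loss read from gamma took 0.784 mM, and 14.0 mM stayed over. With those G readings, my excesses were 25.0% for maple and 14.3% for alder.

The forecast named maple, with 20.3% and 14.5%, noting that “doubling the catalyst does not double Q loss”.

The flasks gave 22.8% in maple and 13.8% in alder, so maple ended higher.

    X + J + Q → J + D (k = 11000 /M²/h)
    X + J + G → J + L (k = 1400 /M²/h)
    2 J ⇌ Z (K = 740 /M, k = 1200 /M/h)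
    X ⇌ E (K = 1.10, k = 1.60 /h)

Maple made 8.26 turnovers against my 9.08, and alder 15.3 against 15.2. A further flask, like alder but with 1.2 mM of J, made 9.16 turnovers against 9.81 from W. Alder ended below maple because it was charged with less J: with maple's J, alder's excess went from 13.8% to 22.8%. The flask held Z, which the number doesn't show: at the end 50.6% of maple's catalyst stood as Z against 33.1% of alder's. With 2 J to Z missing, alder minus maple came to −14 points, against −9 points as run.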